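Readings and results are simulated with made-up constants; scatter was added.

The vessel is closed, stirred and isothermal, and three earlier runs differ in their loading of initiator.

| setting | autumn | winter | noon | ochre | teal |
|---|---|---|---|---|---|
| substrate | 0.050 M | 0.050 M | 0.050 M | 0.050 M | 0.050 M |
| reagent | 1.2 equiv | 1.2 equiv | 1.2 equiv | 1.20 equiv | 1.20 equiv |
| initiator | 1.5 mol% | 3.7 mol% | 5.3 mol% | 6 mol% | 2 mol% |
| remark | run made earlier | run made earlier | run made earlier |  |  |
| time |  |  |  | 0.80 h | 1.5 h |

- autumn (time / min: product / %): 6.00: 3.6; 15.0: 7.9; 30.0: 16.0; 50.0: 27.8
- winter (time / min: product / %): 12.0: 13.6; 25.0: 22.3; 30.0: 23.8; 50.0: 36.9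
- noon (time / min: product / %): 6.00: 7.3; 15.0: 16.2; 30.0: 31.0; 50.0: 44.6

(standard deviation of a reading: 1 percentage point)

* the winner by amount of product, in percent of the substrate charged; "neither" if no more than 2 percentage points parts them (ochre / teal / neither)
* how much product is there at the end, in percent of the substrate charged: ochre
* how much product is there at the end, in percent of the substrate charged: teal



In the noon run, the logarithm of the fraction of the charge that is not product falls nearly in a straight line with time, a pseudo-first-order picture. That slope can be frozen. Noon's last reading gives 0.0118 min⁻¹, the noon rate: the fractional loss of that remainder per minute at noon's loading. My own rule, with the substrate and reagent charges held, scales this rate with the square root of the loading ratio and multiplies by time, which gives a flask's clock. The product fraction is then one minus the exponential of the negative clock.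

Autumn and winter test this rule, since neither set the rate. Autumn's clock of 0.314 gives 26.9 % against a reading of 27.8 %. Winter's clock of 0.493 gives 38.9 % against 36.9 %.

The ladder of lifetimes, the inverse clock rates, runs from fastest to slowest: ochre 79.6 min, noon 84.7 min, winter 101 min, teal 138 min, autumn 159 min. Ochre stops at 48 min, short of its lifetime, and teal stops at 90 min, also short of its own. Their clocks are 0.603 and 0.653, so my reckoning gives ochre 45.3 % and teal 48.0 %. That is a gap of 2.7 percentage points against a margin of 2 points, and teal runs past the last reading, so I call the pair too close to part.

The forecast says neither, with ochre 45.5 % and teal 47 %, and it warns of teal: “Any slow initiator decay would lower this”.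

The flask gives ochre 44.6 % and teal 44.6 %: neither.

    substrate + second chain carrier → by-product + first chain carrier (k = 6800 L mol⁻¹ s⁻¹)
    substrate + initiating radical → capped initiator + first chain carrier (k = 4.60 × 10⁵ L mol⁻¹ s⁻¹)
    2 first chain carrier → ended chains (k = 1.90 × 10⁸ L mol⁻¹ s⁻¹)
    reagent + first chain carrier → product + second chain carrier (k = 3900 L mol⁻¹ s⁻¹)
    initiator → 2 initiating radical (k = 1.30 × 10⁻⁴ s⁻¹)
    crystals ⇌ by-product, rate k6*(cs6 - [by-product]) while solid is left; crystals form when [by-product] > cs6 (solubility = 6.90 mM, k = 0.00160 s⁻¹)

The clock stands 0.70 points above ochre and 3.4 points above teal. Ochre ends with 69 % of its initiator, teal with 50 %. The neighbouring flask is teal with 0.8 mol% of initiator and the same time. Its clock is 0.413, which gives 33.8 %. That neighbouring flask ends with 30.6 % of product and 50 % of its initiator.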